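**Minutes: the flask at late times**

Late in the alder run G still climbs, but ever more slowly, and the meeting started there.

| flask | E | D | X | remark | time |
|---|---|---|---|---|---|
| alder | 0.080 M | 1.3 equiv | 1.05 equiv | run made earlier |  |
| larch | 0.080 M | 1 equiv | 1.05 equiv | run made earlier |  |
| north | 0.080 M | 2.00 equiv | 1.05 equiv |  | 20 d |
| north-east | 0.15 M | 2.00 equiv | 1.05 equiv |  | 20 d |
| south-west | 0.30 M | 2.00 equiv | 1.05 equiv |  | 20 d |

| run | time / d | G / % |
|---|---|---|
| alder | 1.25 | 4.7 |
| alder | 3.00 | 12.9 |
| alder | 4.00 | 16.9 |
| alder | 6.00 | 21.1 |
| alder | 8.00 | 23.8 |
| larch | 0.625 | 1.0 |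
| larch | 1.67 | 5.8 |
| larch | 3.00 | 11.1 |
| larch | 5.00 | 16.6 |
| larch | 8.00 | 20.7 |

(readings scatter by 0.3 percentage points)

- a reading or a percentage of G counts all its forms, free or not
- "hardly changes" means that all values lie within two and a half points (for a concentration: within two and a half percent of the largest)

- amount of G at the end, in percent of the E charged for north, north-east, south-west, in this order
- the shape of the row from first to last (hardly changes / falls, then rises / rises, then falls / falls all the way / rises all the way)

The analyst reported alder gains of 4.2 percentage points up to 6.00 d and 2.7 points up to 8.00 d. A series shrinking by that ratio ends near 28.7%, a rough reading given a scatter of 0.3 points.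

The kineticist pointed to the slow start of larch, 1.0% at 0.625 d, and argued that two pieces stand before G: X makes one from E and one from D, and these then join.

The chair asked for a zero of the scale, and the kineticist offered two. A one-for-one swap at equilibrium, with the equivalents held fixed, gives the same percentage at any concentration, so a flat row is the zero for concentration. X without preference shares itself by charge, so in alder the E piece gets 45.7% and the D piece 59.3% of the E charged.

Supposing X ends up entirely in the two pieces, she divided the concentration of G at the alder ceiling by the product of the free pieces' concentrations. This gave the hold constant, an association constant, of 68.7 L mol⁻¹. Multiplied by the starting concentration of E, it gives a hold number, which grows in step with that concentration.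

For the charges of the new flasks the even share is 35.0% for the E piece and 70.0% for the D piece. Solving for G, the meeting committed to 24.9% for north, 28.4% for north-east and 31.1% for south-west.

The forecast gave 35%, 39% and 44%, shape rises all the way, saying “I expect a modest rise”, and its north figure stands higher than the meeting's.

The flasks give 29.1%, 32.8% and 35.8%: rises all the way.

    X + D → Q (k = 1.48 × 10⁻⁵ L mol⁻¹ s⁻¹)
    X + G → J (k = 6.17 × 10⁻⁶ L mol⁻¹ s⁻¹)
    L ⇌ G, rate k3*(cs3 - [G]) while solid is left; crystals form when [G] > cs3 (solubility = 0.230 M, k = 0.00104 s⁻¹)
    Z + Q ⇌ G (K = 101 L mol⁻¹, k = 0.00145 L mol⁻¹ s⁻¹)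
    E + X → Z (k = 2.47 × 10⁻⁵ L mol⁻¹ s⁻¹)

The gain of 6.8 points from north to south-west owes its largest single effect to the way back from G to Z + Q, since without that way back the change is 0.16 points. The hold number goes from 5.50 in north to 20.6 in south-west, and Z left at the end falls from 13.0% to 5.78%. South-west was reckoned at 31.1% and gives 35.8%, and it used 44.0% of its E, more than the even share of 35.0%.

(All runs were generated by integration from invented constants, and the scatter is random.)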